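**Retrosynthetic overview**

1. Target 13 comes from its 3'-O-benzyl ether 12 by hydrogenolysis. Ring C of 12 comes from chalcone 10 by O1–C2 closure and C2=C3 dehydrogenation.
2. Ring A of chalcone 10 is cut at C4a–C8a (Claisen disconnection). This gives the open 3,5,7-triketo ester 9, which is stored as its enol lactone, the 6-(cinnamoylmethyl)-4-hydroxy-3,5-dimethyl-2-pyrone 8.
3. Pyrone 8 is cut at C4–C4a into the C6-methyl dianion of trimethylhydroxypyrone 7 (from keto ester 5 by acetylation and lactonisation) and the cinnamoyl Weinreb amide 4 (from aldehyde 1 by benzylation and Horner–Wadsworth–Emmons olefination).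
4. Feature on which the plan rests: ring A (C4a, C5, C6, C7, C8, C8a) is a fully substituted benzene ring with oxygen on C5, C7 and C8a, methyl on C6 and C8, and the acyl carbon C4 on C4a. This is a C-methylated acylphloroglucinol, the folded form of a linear poly-β-keto chain with two methyl-branched carbons.
5. Order of rings: ring B is bought; the pyrone ring is a temporary mask (step 4); carbocyclic ring A forms in step 6; pyranone ring C forms in step 7.

Key step: step 6

Remark on the chemistry: compounds 5, 6 and 9 carry only enolisable stereocentres and are handled as stereoisomer and tautomer mixtures. Chalcone 10 may close partly to the racemic flavanone 11 on acidic work-up of step 6; such a mixture would be taken on unchanged, because both converge on flavone 12 in step 7.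

**Route**

Step 1
Reactants: 1 3-hydroxy-4,5-dimethoxybenzaldehyde; 2 benzyl bromide
Product: 3 3-benzyloxy-4,5-dimethoxybenzaldehyde
Conditions: K2CO3, DMF, 60 °C
Reagents that add atoms: none
Why: Williamson ether synthesis on the only phenol should be clean, because the phenoxide formed by K2CO3 is alkylated by the benzylic bromide while the aldehyde is inert under these conditions.

Step 2
Reactants: 3 3-benzyloxy-4,5-dimethoxybenzaldehyde
Product: 4 (E)-3-(3-benzyloxy-4,5-dimethoxyphenyl)-N-methoxy-N-methylprop-2-enamide
Conditions: (EtO)2P(O)CH2C(O)N(OMe)Me, NaH, THF, 0 °C to rt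
Reagents that add atoms: diethyl (N-methoxy-N-methylcarbamoylmethyl)phosphonate, CCOP(=O)(OCC)CC(=O)N(C)OC
Why: Horner–Wadsworth–Emmons olefination with the amide-stabilised phosphonate anion should give the (E)-alkene under thermodynamic control and installs the Weinreb amide in the same operation.

Step 3
Reactants: 5 methyl 2-methyl-3-oxopentanoate
Product: 6 methyl 2,4-dimethyl-3,5-dioxohexanoate
Conditions: NaH, THF, 0 °C; n-BuLi, 0 °C; MeC(O)N(OMe)Me, −78 to 0 °C; then 1 M HCl
Reagents that add atoms: N-methoxy-N-methylacetamide, CC(=O)N(C)OC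
Why: Huckin–Weiler dianion formation places the more reactive carbanion on C4 (the ethyl CH2), which adds to the Weinreb amide to give a chelated tetrahedral intermediate that releases the ketone only on work-up (Weinreb ketone synthesis), so the acidic product cannot quench unreacted dianion.

Step 4
Reactants: 6 methyl 2,4-dimethyl-3,5-dioxohexanoate
Product: 7 4-hydroxy-3,5,6-trimethyl-2H-pyran-2-one
Conditions: DBU, toluene, reflux; then 1 M HCl
Reagents that add atoms: none
Why: DBU enolises the C5 ketone and the enol oxygen attacks the methyl ester in a 6-exo-trig enol lactonisation (intramolecular transesterification), driven by loss of methanol and formation of the stabilised 4-oxido-2-pyrone.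

Step 5
Reactants: 7 4-hydroxy-3,5,6-trimethyl-2H-pyran-2-one; 4 (E)-3-(3-benzyloxy-4,5-dimethoxyphenyl)-N-methoxy-N-methylprop-2-enamide
Product: 8 6-[(E)-4-(3-benzyloxy-4,5-dimethoxyphenyl)-2-oxobut-3-enyl]-4-hydroxy-3,5-dimethyl-2H-pyran-2-one
Conditions: LiN(i-Pr)2 (2.3 equiv), THF, −78 to −30 °C; then 4, −78 to −20 °C; then 1 M HCl
Reagents that add atoms: none
Why: After O–H deprotonation the second equivalent of base removes a proton from the C6 methyl, the only methyl in vinylogous conjugation with the lactone carbonyl, and this dianion should acylate at that carbon by 1,2-addition to the lithium-chelating Weinreb amide (dianion acylation of a 4-hydroxy-6-methyl-2-pyrone combined with the Weinreb ketone synthesis), the ketone being released only on work-up.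

Step 6
Reactants: 8 6-[(E)-4-(3-benzyloxy-4,5-dimethoxyphenyl)-2-oxobut-3-enyl]-4-hydroxy-3,5-dimethyl-2H-pyran-2-one
Product: 10 (E)-3-(3-benzyloxy-4,5-dimethoxyphenyl)-1-(2,4,6-trihydroxy-3,5-dimethylphenyl)prop-2-en-1-one, via triketo ester 9 (not isolated)
Conditions: Mg(OMe)2 (8 equiv), MeOH, reflux, argon; then cold 1 M HCl
Reagents that add atoms: none
Why: Magnesium-bound methoxide adds to the lactone carbonyl (pyrone C2) and opens the O1–C2 bond to the magnesium-chelated triketo ester 9, whose C6 methylene, the only carbon between two ketones that bears no methyl group, attacks the ester carbonyl C1 in an intramolecular Claisen (Dieckmann-type) condensation; loss of methoxide and enolisation then give the aromatic acylphloroglucinol, so that the new bond is C4a–C8a of the flavone. The closest known reaction type is the Mg(OMe)2-mediated conversion of 6-(2-oxoalkyl)-4-hydroxy-2-pyrones and 3,5,7-triketo esters into acylphloroglucinols. Carbocyclic ring A closes in a 6-exo-trig mode at the ester carbon. No stereocentre is created, and the enolisable ones of 9 disappear on aromatisation. The step needs Claisen folding to win over aldol folding (C2 onto the C7 ketone), Michael closure (C4 or the C5 enol oxygen onto C9) and retro-Claisen methanolysis; the methyl groups on C2 and C4 make the carbon-centred alternatives quaternary and unable to aromatise so that they revert, magnesium chelation holds the chain folded and shields the β-diketone units from cleavage, and aromatisation makes the Claisen product the irreversible sink.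

Step 7
Reactants: 10 (E)-3-(3-benzyloxy-4,5-dimethoxyphenyl)-1-(2,4,6-trihydroxy-3,5-dimethylphenyl)prop-2-en-1-one
Product: 12 3'-benzyloxy-5,7-dihydroxy-4',5'-dimethoxy-6,8-dimethylflavone, via racemic flavanone 11 (not isolated)
Conditions: I2 (0.1 equiv), DMSO, 120 °C
Reagents that add atoms: none
Why: Iodine–DMSO oxidative cyclisation of a 2'-hydroxychalcone should apply, in which one of the two equivalent ortho hydroxyls closes onto the enone by 6-endo-trig oxa-Michael addition, α-iodination and loss of HI introduce the C2=C3 bond while DMSO reoxidises HI, and the fully substituted ring A offers no free position for iodination.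

Step 8
Reactants: 12 3'-benzyloxy-5,7-dihydroxy-4',5'-dimethoxy-6,8-dimethylflavone
Product: 13 5,7,3'-trihydroxy-4',5'-dimethoxy-6,8-dimethylflavone
Conditions: H2 (1 atm), 10% Pd/C, THF–MeOH, rt
Reagents that add atoms: none
Why: Catalytic hydrogenolysis of the aryl benzyl ether should be much faster than reduction of the conjugated C2=C3 bond of the chromone (a vinylogous ester), so stopping after one equivalent of H2 should leave the flavone core intact.

**Compound list**

1 | 3-hydroxy-4,5-dimethoxybenzaldehyde | COc1cc(C=O)cc(O)c1OC | starting material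
2 | benzyl bromide | BrCc1ccccc1 | starting material
3 | 3-benzyloxy-4,5-dimethoxybenzaldehyde | COc1cc(C=O)cc(OCc2ccccc2)c1OC | intermediate
4 | (E)-3-(3-benzyloxy-4,5-dimethoxyphenyl)-N-methoxy-N-methylprop-2-enamide | CON(C)C(=O)/C=C/c1cc(OC)c(OC)c(OCc2ccccc2)c1 | intermediate
5 | methyl 2-methyl-3-oxopentanoate (racemic) | CCC(=O)C(C)C(=O)OC | starting material
6 | methyl 2,4-dimethyl-3,5-dioxohexanoate (stereoisomer and tautomer mixture) | CC(=O)C(C)C(=O)C(C)C(=O)OC | intermediate
7 | 4-hydroxy-3,5,6-trimethyl-2H-pyran-2-one | Cc1oc(=O)c(C)c(O)c1C | intermediate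
8 | 6-[(E)-4-(3-benzyloxy-4,5-dimethoxyphenyl)-2-oxobut-3-enyl]-4-hydroxy-3,5-dimethyl-2H-pyran-2-one | Cc1c(O)c(C)c(CC(=O)/C=C/c2cc(OC)c(OC)c(OCc3ccccc3)c2)oc1=O | intermediate
9 | methyl (E)-9-(3-benzyloxy-4,5-dimethoxyphenyl)-2,4-dimethyl-3,5,7-trioxonon-8-enoate (stereoisomer and tautomer mixture, as its magnesium chelate in the flask) | COC(=O)C(C)C(=O)C(C)C(=O)CC(=O)/C=C/c1cc(OC)c(OC)c(OCc2ccccc2)c1 | intermediate (not isolated)
10 | (E)-3-(3-benzyloxy-4,5-dimethoxyphenyl)-1-(2,4,6-trihydroxy-3,5-dimethylphenyl)prop-2-en-1-one | O=C(/C=C/c1cc(OC)c(OC)c(OCc2ccccc2)c1)c1c(O)c(C)c(O)c(C)c1O | intermediate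
11 | racemic 2-(3-benzyloxy-4,5-dimethoxyphenyl)-5,7-dihydroxy-6,8-dimethylchroman-4-one | COc1cc(C2CC(=O)c3c(O)c(C)c(O)c(C)c3O2)cc(OCc2ccccc2)c1OC | intermediate (not isolated)
12 | 3'-benzyloxy-5,7-dihydroxy-4',5'-dimethoxy-6,8-dimethylflavone | COc1cc(-c2cc(=O)c3c(O)c(C)c(O)c(C)c3o2)cc(OCc2ccccc2)c1OC | intermediate
13 | 5,7,3'-trihydroxy-4',5'-dimethoxy-6,8-dimethylflavone | COc1cc(-c2cc(=O)c3c(O)c(C)c(O)c(C)c3o2)cc(O)c1OC | target

**Step count**

Total: 8 steps. Longest linear sequence: 6 steps (1 → 3 → 4 → 8 → 10 → 12 → 13, or equally 5 → 6 → 7 → 8 → 10 → 12 → 13).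

**Steps most likely to fail**

Step 6. The doubly deprotonated, electron-rich pyrone may resist methanolysis, or the opened chain may be consumed by retro-Claisen methanolysis or aldol folding before the Claisen closure takes place. The fallback builds the chalcone by Claisen–Schmidt condensation on a preformed ring A; it sets out from aldehyde 3 and comes back to the route at chalcone 10. Purchased 2',4',6'-trihydroxyacetophenone would be C-methylated twice (MeI, NaOMe, MeOH) to 2',4',6'-trihydroxy-3',5'-dimethylacetophenone F1. MOMCl and i-Pr2NEt in CH2Cl2 would then protect two phenols and leave the carbonyl-chelated ortho hydroxyl free, giving 2'-hydroxy-4',6'-bis(methoxymethoxy)-3',5'-dimethylacetophenone F2. Condensation of F2 with aldehyde 3 (KOH, EtOH, rt) would give (E)-3-(3-benzyloxy-4,5-dimethoxyphenyl)-1-[2-hydroxy-4,6-bis(methoxymethoxy)-3,5-dimethylphenyl]prop-2-en-1-one F3. HCl in MeOH at 40 °C would remove both acetals and return chalcone 10; any flavanone 11 formed alongside is an equally good substrate for step 7.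

Step 5. The dianion may add in conjugate fashion to the cinnamoyl amide instead of attacking its carbonyl, or the second deprotonation of the poorly soluble lithium pyronate may stay incomplete. The fallback replaces acylation by aldol addition and oxidation; it sets out from amide 4 and pyrone 7 and comes back at pyrone 8. Amide 4 would be reduced with i-Bu2AlH (THF, −78 °C) to (E)-3-(3-benzyloxy-4,5-dimethoxyphenyl)prop-2-enal F4. The dianion of 7 (LiN(i-Pr)2, THF, −78 °C) would add 1,2 to this enal to give racemic 6-[(E)-4-(3-benzyloxy-4,5-dimethoxyphenyl)-2-hydroxybut-3-enyl]-4-hydroxy-3,5-dimethyl-2H-pyran-2-one F5. MnO2 in CH2Cl2 at rt would oxidise the allylic alcohol of F5 selectively to ketone 8.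

Step 7. The free, electron-rich phloroglucinol ring may be degraded oxidatively in hot iodine–DMSO, the HI formed may cleave the benzyl ether, or the dehydrogenation may stall at the flavanone stage. The fallback separates cyclisation from dehydrogenation and masks the phenols; it sets out from chalcone 10 and comes back at flavone 12. Chalcone 10 would be isomerised to flavanone 11 (NaOAc, EtOH, reflux) and acetylated (Ac2O, pyridine, DMAP) to racemic 5,7-diacetoxy-2-(3-benzyloxy-4,5-dimethoxyphenyl)-6,8-dimethylchroman-4-one F6. DDQ in refluxing dioxane would dehydrogenate it to 5,7-diacetoxy-3'-benzyloxy-4',5'-dimethoxy-6,8-dimethylflavone F7. K2CO3 in MeOH at rt would remove the acetates and give flavone 12.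

**Further compounds**

F1 | step 6 | 2',4',6'-trihydroxy-3',5'-dimethylacetophenone | CC(=O)c1c(O)c(C)c(O)c(C)c1O
F2 | step 6 | 2'-hydroxy-4',6'-bis(methoxymethoxy)-3',5'-dimethylacetophenone | CC(=O)c1c(O)c(C)c(OCOC)c(C)c1OCOC
F3 | step 6 | (E)-3-(3-benzyloxy-4,5-dimethoxyphenyl)-1-[2-hydroxy-4,6-bis(methoxymethoxy)-3,5-dimethylphenyl]prop-2-en-1-one | O=C(/C=C/c1cc(OC)c(OC)c(OCc2ccccc2)c1)c1c(O)c(C)c(OCOC)c(C)c1OCOC
F4 | step 5 | (E)-3-(3-benzyloxy-4,5-dimethoxyphenyl)prop-2-enal | O=C/C=C/c1cc(OC)c(OC)c(OCc2ccccc2)c1
F5 | step 5 | racemic 6-[(E)-4-(3-benzyloxy-4,5-dimethoxyphenyl)-2-hydroxybut-3-enyl]-4-hydroxy-3,5-dimethyl-2H-pyran-2-one | Cc1c(O)c(C)c(CC(O)/C=C/c2cc(OC)c(OC)c(OCc3ccccc3)c2)oc1=O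
F6 | step 7 | racemic 5,7-diacetoxy-2-(3-benzyloxy-4,5-dimethoxyphenyl)-6,8-dimethylchroman-4-one | COc1cc(C2CC(=O)c3c(OC(C)=O)c(C)c(OC(C)=O)c(C)c3O2)cc(OCc2ccccc2)c1OC
F7 | step 7 | 5,7-diacetoxy-3'-benzyloxy-4',5'-dimethoxy-6,8-dimethylflavone | COc1cc(-c2cc(=O)c3c(OC(C)=O)c(C)c(OC(C)=O)c(C)c3o2)cc(OCc2ccccc2)c1OC
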